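A small charge shows the habit of this flask: the west run, with 0.250 M of starting material and 0.0500 M of free catalyst, reads 0.099 M of product at 17 min and 0.101 M at 29 min, so it has nearly stopped.

| flask | starting material | free catalyst | time |
|---|---|---|---|
| north | 0.500 M | 0.0500 M |  |
| west | 0.250 M | 0.0500 M |  |
| north-east | 0.500 M | 0.150 M |  |
| south | 1.50 M | 0.0500 M |  |
| south-east | 0.500 M | 0.0500 M | 170 min |

| north run: time / min | north run: [product] / M | west run: time / min | west run: [product] / M | north-east run: time / min | north-east run: [product] / M | south run: time / min | south run: [product] / M |
|---|---|---|---|---|---|---|---|
| 4.1 | 0.085 | 4.1 | 0.045 | 4.1 | 0.200 | 4.1 | 0.193 |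
| 8.3 | 0.132 | 8.3 | 0.065 | 8.3 | 0.279 | 8.3 | 0.327 |
| 12 | 0.151 | 12 | 0.080 | 12 | 0.297 | 12 | 0.400 |
| 17 | 0.179 | 17 | 0.099 | 17 | 0.317 | 17 | 0.472 |
| 21 | 0.189 | 21 | 0.094 | 21 | 0.330 | 21 | 0.496 |
| 25 | 0.191 | 25 | 0.104 | 25 | 0.323 | 25 | 0.518 |
| 29 | 0.201 | 29 | 0.101 | 29 | 0.318 | 29 | 0.530 |

(standard deviation of a reading: 0.004 M)

* the power of [free catalyst] that the first rate follows, about the charge of the north run; measure it at two percent of starting material made into product
* the power of [starting material] that the first rate follows, about the charge of the north run; measure it at two percent of starting material made into product (one fixed amount of product, the same in the runs compared)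
* product in the south-east run at 170 min, as a share of the starting material charged

- Overall: starting material -> product, with free catalyst as catalyst.
- Constant volume, constant temperature.
- What is held in complexes is read along with the free species.
- An order is taken over about fifteen percent of the charge, up and down.

Logarithms turn such a stop into one number. In the north run, the last reading leaves 0.299 M of the charge not made into product, which gives 0.223: this is the reach, the powers of ten by which the part of the charge not made into product has fallen at the last reading. The west run reads 0.225, so going from the west charge of starting material to the doubled north charge, at the same free catalyst, leaves the reach about equal. The south run, still rising, reads 0.189. The north-east run, with 0.150 M of free catalyst, reads 0.439, about twice the north value.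

The south-east run repeats the north charge, so, taking the north run as stopped at its last reading, the north reach gives an estimated share of 40.2%. The weak link is that single reading, which stands 0.0100 M above the one before it, against a scatter of 0.004 M. Pooling the last 3 readings of the north and west runs over their charges gives my own figure, 39.1%.

The forecast gives orders of 1 in free catalyst and 0.83 in starting material, and a share of 41.5%, higher than my figure. It says: “South-east repeats north, and by 170 min the catalyst is dead.”

The flask gives 1.0, 0.84 and 39.7% at 170 min, and the forecast's 3 values stand within their margins.

    free catalyst + starting material ⇌ catalyst-substrate complex, settled at all times (0.5960 /M)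
    catalyst-substrate complex ⇌ product + free catalyst (2.340 /min, 0.2484 /M/min)
    starting material → decomposed substrate (0.03150 /min)
    free catalyst → spent catalyst (0.07800 /min)

A fit with the main steps alone puts the south-east run at 60.5%, which is 21 percentage points above the flask. The south-east share at 170 min is a reach of 0.220, beside 0.223 for the north run at 29 min. The forecast's share does not carry over to another free catalyst charge: the north-east run, at 0.150 M, reads 63.6% at 29 min. Half turned needs a reach of 0.301, which is more than the north run's 0.223 but less than the north-east run's 0.439, and the north-east run passed half at 6.30 min.

The earlier runs and the new flask come from a simulation for substances that don't exist; noise was put on by code.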